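# Total synthesis of integric acid by enantioselective dearomative ring closure

## Retrosynthetic overview

1. The endgame is a single acidolysis that frees the C4 acid (from a t-Bu ester) and the C12 aldehyde (from a diethyl acetal). Before that, 1,4-hydride addition to a Δ6 cross-conjugated dienone creates C7.
2. The C1 ester comes from Yamaguchi coupling with (S,E)-2,4-dimethyloct-2-enoic acid. The C7 side arm comes from Stille coupling of a 7-iodo-dienone with an α-stannyl acrolein acetal.
3. The 1β-OH comes from vinylogous Rubottom oxidation of a silyl trienol ether. That same silyl ether masks the dienone while CuH saturates the Δ3 enoate and sets C4.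
4. The key disconnection is C4–C5, made by a Pd-catalysed enantioselective dearomative vinylation of a p-cresol. Ring B is the starting arene. Ring A closes second and creates the quaternary C5, so no Robinson or Wieland–Miescher chemistry is used.
5. The cyclisation precursor comes from 3-bromo-4-methylphenol, allyl alcohol (Heck) and a bromo-ylide (Wittig).

**Assumptions**
- Eremophilane numbering is used in the "Why" lines: C1 = acyloxy carbon, C4 = CO2H carbon, C5 = quaternary carbon, C7 = side-arm carbon, C8 = ketone, with C9=C10. β means the face carrying the C5 methyl.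
- The antipode of the P-chiral ligand in Step 11 is chosen by a pilot run to give (8aS)-18.

## Fragment A: side-chain acid

**Step 1**
Reactants: 1 (S)-4-benzyl-1,3-oxazolidin-2-one; 2 hexanoyl chloride
Product: 3 (S)-4-benzyl-3-hexanoyl-1,3-oxazolidin-2-one
Conditions: n-BuLi, THF, −78 °C; then 2, −78 → 0 °C
Reagents that add atoms: hexanoyl chloride, CCCCCC(=O)Cl
Why: N-acylation of the lithiated Evans auxiliary, with no new stereocentre formed.

**Step 2**
Reactants: 3
Product: 4 (S)-4-benzyl-3-[(S)-2-methylhexanoyl]-1,3-oxazolidin-2-one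
Conditions: NaHMDS, THF, −78 °C; MeI, −78 °C
Reagents that add atoms: methyl iodide, CI
Why: Evans asymmetric alkylation, in which MeI attacks the chelated Z-sodium enolate anti to the benzyl group to give the (S)-α-methyl centre (the future C4′), and the minor diastereomer is removed by chromatography.

**Step 3**
Reactants: 4
Product: 5 (S)-2-methylhexan-1-ol
Conditions: LiBH4, MeOH (1 equiv), Et2O, 0 °C
Reagents that add atoms: none
Why: Reductive removal of the auxiliary, during which the stereocentre is never enolised.

**Step 4**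
Reactants: 5
Product: 6 (S)-2-methylhexanal (used crude at once)
Conditions: (COCl)2, DMSO, i-Pr2NEt, CH2Cl2, −78 °C
Reagents that add atoms: none
Why: Swern oxidation at low temperature followed by immediate use avoids α-epimerisation.

**Step 5**
Reactants: 6; 7 ethyl 2-(triphenylphosphoranylidene)propanoate
Product: 8 ethyl (2E,4S)-2,4-dimethyloct-2-enoate
Conditions: CH2Cl2, 0 °C → rt
Reagents that add atoms: ylide 7, CCOC(=O)C(C)=P(c1ccccc1)(c1ccccc1)c1ccccc1
Why: Wittig olefination with a stabilised α-methyl ylide gives the E-trisubstituted enoate (>20:1) under non-basic conditions.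

**Step 6**
Reactants: 8
Product: 9 (2E,4S)-2,4-dimethyloct-2-enoic acid
Conditions: LiOH, THF/MeOH/H2O, 45 °C; then aq. KHSO4
Reagents that add atoms: lithium hydroxide, [Li+].[OH-]
Why: Saponification, in which the conjugated E-enoate does not deconjugate, so C4′ is retained.

## Fragment B: acrolein α-anion equivalent

**Step 7**
Reactants: 10 3,3-diethoxyprop-1-yne
Product: 11 tributyl(3,3-diethoxyprop-1-en-2-yl)stannane
Conditions: Bu3SnH, PdCl2(PPh3)2 (2 mol %), THF, 0 °C → rt
Reagents that add atoms: tributyltin hydride, CCCC[SnH](CCCC)CCCC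
Why: Pd-catalysed syn-hydrostannation places tin on the internal carbon next to the electron-withdrawing acetal, and the minor (E)-β-isomer is removed by chromatography.

## Fragment C: bromo-ylide

**Step 8**
Reactants: 12 tert-butyl (triphenylphosphoranylidene)acetate
Product: 13 tert-butyl 2-bromo-2-(triphenylphosphoranylidene)acetate
Conditions: NBS (0.98 equiv), CH2Cl2, −20 °C; aq. K2CO3 wash
Reagents that add atoms: N-bromosuccinimide, O=C1CCC(=O)N1Br
Why: Electrophilic bromination of the stabilised ylide followed by deprotonation of the bromophosphonium salt gives the stable bromo-ylide.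

## Main line

**Step 9**
Reactants: 14 3-bromo-4-methylphenol; 15 allyl alcohol
Product: 16 3-(5-hydroxy-2-methylphenyl)propanal
Conditions: Pd(OAc)2 (3 mol %), n-Bu4NCl, NaHCO3, DMF, 90 °C
Reagents that add atoms: allyl alcohol, C=CCO
Why: Jeffery–Heck arylation of allyl alcohol, in which β-hydride elimination toward the carbinol and tautomerisation deliver the aldehyde (C1–C3) directly and the free phenol is tolerated.

**Step 10**
Reactants: 16; 13
Product: 17 tert-butyl (Z)-2-bromo-5-(5-hydroxy-2-methylphenyl)pent-2-enoate
Conditions: CH2Cl2, rt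
Reagents that add atoms: bromo-ylide 13, CC(C)(C)OC(=O)C(Br)=P(c1ccccc1)(c1ccccc1)c1ccccc1
Why: Wittig reaction of the stabilised bromo-ylide puts the ester trans to the chain, giving the Z isomer with Br cis to C2, which is the geometry ring closure needs.

**Step 11 (key step)**
Reactants: 17
Product: 18 tert-butyl (8aS)-8a-methyl-6-oxo-3,4,6,8a-tetrahydronaphthalene-1-carboxylate
Conditions: [Pd(cinnamyl)Cl]2 (2.5 mol %), P-stereogenic dihydrobenzooxaphosphole biaryl monophosphine (AntPhos/BI-DIME class, 6 mol %), K2CO3, toluene (0.03 M), 90 °C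
Reagents that add atoms: none
Why: Proposed new method: Pd(0) inserts into the C(sp2)–Br bond of the α-bromoenoate, the phenoxide binds, and dearomative C-palladation at the methyl-bearing para carbon followed by C–C reductive elimination from a seven-membered palladacycle closes ring A and creates quaternary C5, its face chosen by the bulky chiral ligand; the closest known reaction type is the Pd-catalysed enantioselective dearomative cyclisation of p-alkylphenols carrying a meta-CH2CH2-(2-bromoaryl) tether, to which this vinyl bromide is isosteric.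

**Step 12**
Reactants: 18
Product: 19 tert-butyl (8aS)-6-[(tert-butyldimethylsilyl)oxy]-8a-methyl-3,8a-dihydronaphthalene-1-carboxylate
Conditions: TBSOTf (1.3 equiv), Et3N, CH2Cl2, 0 °C
Reagents that add atoms: TBSOTf, CC(C)(C)[Si](C)(C)OS(=O)(=O)C(F)(F)F
Why: Soft enolisation of the cross-conjugated dienone, which has no α-H, so only the γ-protons at C1 can be removed and the linear silyl trienol ether forms.

**Step 13**
Reactants: 19
Product: 20 tert-butyl (1S,8aR)-6-[(tert-butyldimethylsilyl)oxy]-8a-methyl-1,2,3,8a-tetrahydronaphthalene-1-carboxylate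
Conditions: Cu(OAc)2·H2O (5 mol %), 1,2-bis(diphenylphosphino)benzene (5 mol %), PMHS, t-BuOH, toluene, 0 °C → rt
Reagents that add atoms: none
Why: Copper hydride conjugate reduction, where the Δ3 enoate is the only Michael acceptor while the dienone is masked, so hydride adds to C3 and the copper enolate is protonated on the α face, anti to the adjacent axial C5 methyl, giving the equatorial 4β-ester (4S).

**Step 14**
Reactants: 20
Product: 21 tert-butyl (1S,4R,8aR)-4-hydroxy-8a-methyl-6-oxo-1,2,3,4,6,8a-hexahydronaphthalene-1-carboxylate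
Conditions: m-CPBA (1.05 equiv), NaHCO3, CH2Cl2, −30 °C; then Et3N·3HF, THF, 0 °C
Reagents that add atoms: m-CPBA, O=C(OO)c1cccc(Cl)c1
Why: Vinylogous Rubottom oxidation, in which the peracid attacks the γ-terminus C1 along the axial trajectory of the ring-A half-chair (β face), as in the 6β-hydroxylation of steroidal dienol ethers, giving 1β-OH (1R) and regenerating the dienone.

**Step 15**
Reactants: 21
Product: 22 tert-butyl (1S,4R,8aS)-4-hydroxy-7-iodo-8a-methyl-6-oxo-1,2,3,4,6,8a-hexahydronaphthalene-1-carboxylate (same geometry; the descriptor changes only because of iodine priority)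
Conditions: I2, DMAP (0.2 equiv), pyridine/CH2Cl2, rt, dark
Reagents that add atoms: iodine, II
Why: Johnson α-iodination by addition, iodination and elimination can run only on the Δ6 enone because C10 is fully substituted, so iodine goes to C7 alone.

**Step 16**
Reactants: 22; 11
Product: 23 tert-butyl (1S,4R,8aR)-7-(3,3-diethoxyprop-1-en-2-yl)-4-hydroxy-8a-methyl-6-oxo-1,2,3,4,6,8a-hexahydronaphthalene-1-carboxylate
Conditions: Pd(PPh3)4 (5 mol %), CuTC, [n-Bu4N][Ph2PO2], DMF, rt
Reagents that add atoms: stannane 11, C=C([Sn](CCCC)(CCCC)CCCC)C(OCC)OCC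
Why: Copper-assisted Stille coupling of an α-iodoenone under neutral conditions at rt tolerates the free alcohol, the acetal and the t-Bu ester, and running it before acylation means Pd(0) never meets an allylic ester.

**Step 17**
Reactants: 23; 9
Product: 24 tert-butyl (1S,4R,8aR)-7-(3,3-diethoxyprop-1-en-2-yl)-4-{[(2E,4S)-2,4-dimethyloct-2-enoyl]oxy}-8a-methyl-6-oxo-1,2,3,4,6,8a-hexahydronaphthalene-1-carboxylate
Conditions: 9, 2,4,6-Cl3C6H2COCl, Et3N, toluene, rt; then 23, DMAP, rt → 40 °C
Reagents that add atoms: acid 9, CCCC[C@H](C)/C=C(\C)C(=O)O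
Why: Yamaguchi esterification acylates the hindered axial alcohol with retention at C1, and any minor core enantiomer from Step 11 becomes a separable diastereomer here.

**Step 18**
Reactants: 24
Product: 25 tert-butyl (1S,4R,7S,8aR)-7-(3,3-diethoxyprop-1-en-2-yl)-4-{[(2E,4S)-2,4-dimethyloct-2-enoyl]oxy}-8a-methyl-6-oxo-1,2,3,4,6,7,8,8a-octahydronaphthalene-1-carboxylate
Conditions: [(Ph3P)CuH]6 (0.3 equiv), degassed toluene, rt; then AcOH/THF, −78 °C
Reagents that add atoms: none
Why: Stryker conjugate reduction adds hydride to C6 of the Δ6 enone (Δ9 is β,β-disubstituted and the side-chain enoate is far slower), kinetic α-protonation at C7 keeps the 1,1-disubstituted alkene out of conjugation, and the side arm ends equatorial (7S, trans to C5-Me) because the axial epimer suffers a 1,3-diaxial clash and relaxes through the enol.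

**Step 19**
Reactants: 25
Product: 26 integric acid, (1S,4R,7S,8aR)-4-{[(2E,4S)-2,4-dimethyloct-2-enoyl]oxy}-8a-methyl-6-oxo-7-(3-oxoprop-1-en-2-yl)-1,2,3,4,6,7,8,8a-octahydronaphthalene-1-carboxylic acid
Conditions: TFA/CH2Cl2 (1:3), H2O (5 equiv), 0 °C → rt
Reagents that add atoms: water, O
Why: Acidolysis removes isobutene from the t-Bu ester and hydrolyses the allylic acetal in one operation, while the secondary enoate ester and all stereocentres are untouched because C7 is already the thermodynamic epimer.

## Compound list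

| No. | Name | SMILES | Role |
|---|---|---|---|
| 1 | (S)-4-benzyl-1,3-oxazolidin-2-one | O=C1N[C@@H](Cc2ccccc2)CO1 | starting material |
| 2 | hexanoyl chloride | CCCCCC(=O)Cl | starting material |
| 3 | (S)-4-benzyl-3-hexanoyloxazolidin-2-one | CCCCCC(=O)N1[C@@H](Cc2ccccc2)COC1=O | intermediate |
| 4 | (S)-4-benzyl-3-[(S)-2-methylhexanoyl]oxazolidin-2-one | CCCC[C@H](C)C(=O)N1[C@@H](Cc2ccccc2)COC1=O | intermediate |
| 5 | (S)-2-methylhexan-1-ol | CCCC[C@H](C)CO | intermediate |
| 6 | (S)-2-methylhexanal | CCCC[C@H](C)C=O | intermediate |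
| 7 | ethyl 2-(triphenylphosphoranylidene)propanoate | CCOC(=O)C(C)=P(c1ccccc1)(c1ccccc1)c1ccccc1 | starting material |
| 8 | ethyl (2E,4S)-2,4-dimethyloct-2-enoate | CCCC[C@H](C)/C=C(\C)C(=O)OCC | intermediate |
| 9 | (2E,4S)-2,4-dimethyloct-2-enoic acid | CCCC[C@H](C)/C=C(\C)C(=O)O | intermediate |
| 10 | 3,3-diethoxyprop-1-yne | C#CC(OCC)OCC | starting material |
| 11 | tributyl(3,3-diethoxyprop-1-en-2-yl)stannane | C=C([Sn](CCCC)(CCCC)CCCC)C(OCC)OCC | intermediate |
| 12 | tert-butyl (triphenylphosphoranylidene)acetate | CC(C)(C)OC(=O)C=P(c1ccccc1)(c1ccccc1)c1ccccc1 | starting material |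
| 13 | tert-butyl 2-bromo-2-(triphenylphosphoranylidene)acetate | CC(C)(C)OC(=O)C(Br)=P(c1ccccc1)(c1ccccc1)c1ccccc1 | intermediate |
| 14 | 3-bromo-4-methylphenol | Cc1ccc(O)cc1Br | starting material |
| 15 | allyl alcohol | C=CCO | starting material |
| 16 | 3-(5-hydroxy-2-methylphenyl)propanal | Cc1ccc(O)cc1CCC=O | intermediate |
| 17 | tert-butyl (Z)-2-bromo-5-(5-hydroxy-2-methylphenyl)pent-2-enoate | Cc1ccc(O)cc1CC/C=C(\Br)C(=O)OC(C)(C)C | intermediate |
| 18 | tert-butyl (8aS)-8a-methyl-6-oxo-3,4,6,8a-tetrahydronaphthalene-1-carboxylate | O=C1C=C[C@@]2(C)C(=C1)CCC=C2C(=O)OC(C)(C)C | intermediate |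
| 19 | tert-butyl (8aS)-6-(TBSO)-8a-methyl-3,8a-dihydronaphthalene-1-carboxylate | C1=C[C@@]2(C)C(C=C1O[Si](C)(C)C(C)(C)C)=CCC=C2C(=O)OC(C)(C)C | intermediate |
| 20 | tert-butyl (1S,8aR)-6-(TBSO)-8a-methyl-1,2,3,8a-tetrahydronaphthalene-1-carboxylate | C1=C[C@@]2(C)C(C=C1O[Si](C)(C)C(C)(C)C)=CCC[C@@H]2C(=O)OC(C)(C)C | intermediate |
| 21 | tert-butyl (1S,4R,8aR)-4-hydroxy-8a-methyl-6-oxo-1,2,3,4,6,8a-hexahydronaphthalene-1-carboxylate | O=C1C=C[C@@]2(C)C(=C1)[C@H](O)CC[C@@H]2C(=O)OC(C)(C)C | intermediate |
| 22 | 7-iodo derivative of 21, (1S,4R,8aS) | O=C1C(I)=C[C@@]2(C)C(=C1)[C@H](O)CC[C@@H]2C(=O)OC(C)(C)C | intermediate |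
| 23 | 7-(3,3-diethoxyprop-1-en-2-yl) derivative of 21, (1S,4R,8aR) | C=C(C(OCC)OCC)C1=C[C@@]2(C)C(=CC1=O)[C@H](O)CC[C@@H]2C(=O)OC(C)(C)C | intermediate |
| 24 | (2E,4S)-2,4-dimethyloct-2-enoate ester of 23 | C=C(C(OCC)OCC)C1=C[C@@]2(C)C(=CC1=O)[C@H](OC(=O)/C(C)=C/[C@@H](C)CCCC)CC[C@@H]2C(=O)OC(C)(C)C | intermediate |
| 25 | 7,8-dihydro derivative of 24, (1S,4R,7S,8aR) | C=C(C(OCC)OCC)[C@@H]1C[C@@]2(C)C(=CC1=O)[C@H](OC(=O)/C(C)=C/[C@@H](C)CCCC)CC[C@@H]2C(=O)OC(C)(C)C | intermediate |
| 26 | integric acid | C=C(C=O)[C@@H]1C[C@@]2(C)C(=CC1=O)[C@H](OC(=O)/C(C)=C/[C@@H](C)CCCC)CC[C@@H]2C(=O)O | target |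

## Step count

- Total steps: 19
- Longest linear sequence: 11 (Steps 9–19, from 3-bromo-4-methylphenol)

## Three steps most likely to fail

**1. Step 11, the dearomative vinylation**
- Failure modes: attack at the free ortho carbon C9 followed by rearomatisation, loss of HBr or oxa-Michael side reactions of the bromoenoate, or low ee.
- Fallback: abandon Pd and use an ionic dearomatisation.
  - Make tert-butyl 2-bromo-5-(5-hydroxy-2-methylphenyl)pentanoate by Heck reaction with tert-butyl pent-4-enoate, hydrogenation and α-bromination.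
  - Close ring A by Winstein–Masamune phenolate para-alkylation (KOt-Bu, t-BuOH). This gives the racemic dienone with C4 already sp3, so Step 13 is no longer needed.
  - Resolve the material as the diastereomeric esters formed with enantiopure 9 in Step 17.

**2. Step 13, the CuH reduction and C4 protonation**
- Failure modes: slow hydride delivery to the hindered enoate, or poor facial selectivity at C4.
- Fallback: set C4 by hydrogenation instead of protonation.
  - Cleave the t-Bu ester of 18 and hydrogenate the Δ3 unsaturated acid with Ru(OAc)2(BINAP)/H2. Only the chelating unsaturated acid is expected to react, and the catalyst antipode is matched to α-face delivery.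
  - Re-esterify with tert-butyl trichloroacetimidate, then silylate as in Step 12 to rejoin the route at 20.

**3. Step 18, reduction of the 2-alkenyl dienone**
- Failure modes: γ-protonation to the conjugated Δ7(11) enone, the wrong C7 epimer, or reduction of the side-chain enoate.
- Fallback: never form the 2-alkenyl dienone.
  - Acylate 21 directly with 9 and saturate Δ6 with RhCl(PPh3)3/H2, following the Δ1-selective precedent in steroidal 1,4-dien-3-ones.
  - Form the kinetic C7 TMS enol ether (LiHMDS/TMSCl).
  - Attach the side arm by Cu-catalysed α-alkenylation with the alkenyl(mesityl)iodonium triflate made from 11. This reaches 25 without Pd(0) or hydride.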